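A direct plan would build ring C first and ring A last: a [3+3] cyclocondensation of a dialkoxy silyl enol ether with a malonyl unit would give pyranone A1, two acylations and a cyclodehydration would give pyranopyrandione A2, and an alkoxide would open its lactone and reclose it by Claisen condensation to dihydroxyflavone A3, whose 7-O-methyl ether A4 would be debenzylated.
Its weakest steps would be: the cyclocondensation to A1, since the dialkoxy enol ether can be acylated at oxygen or at either carbon; the lactone opening and Claisen reclosure of A2, since attack at the 4-pyranone and relactonisation would compete and close precedent is lacking; the partial methylation of A3, a step that only corrects the oxygen pattern.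

The route rests on the para relation of the C5 hydroxyl and the C8 methoxy group on ring A, a hydroquinone monomethyl ether. Ring A is bought whole as 1,2,3,4-tetramethoxybenzene, so that its methoxy groups are present from the start, and ring C is closed last through the O1–C8a bond at an unfunctionalised arene carbon: oxidative dearomatisation of the 2'-hydroxyaryl diketone 8 to a quinone monoketal, conjugate addition of the diketone enol oxygen and loss of methanol. One operation thus installs the fifth ring-A oxygen, closes ring C and leaves the 5-hydroxyl free, so no pyranone construction, ring transformation or late methylation is needed.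

Key step: step 4

Assumption: 1,2,3,4-tetramethoxybenzene and 4-(allyloxy)benzoyl chloride are taken as catalogue compounds.

**Step 1**
Reactants: 1 1,2,3,4-tetramethoxybenzene; 2 N,2-dimethoxy-N-methylacetamide
Product: 4 2-methoxy-1-(2,3,4,5-tetramethoxyphenyl)ethan-1-one, via aryllithium 3 (not isolated)
Conditions: n-BuLi (1.1 equiv), TMEDA (1.1 equiv), THF, 0 °C; then 2 (1.2 equiv), −78 °C to 0 °C; 1 M HCl
Reagents that add atoms: none
Why: Directed ortho-lithiation at one of the two equivalent free positions next to a methoxy group, followed by a Weinreb ketone synthesis in which the chelated tetrahedral adduct prevents over-addition, should give the α-methoxy ketone as a single regioisomer.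

**Step 2**
Reactants: 4 2-methoxy-1-(2,3,4,5-tetramethoxyphenyl)ethan-1-one
Product: 6 1-(2-hydroxy-3,4,5-trimethoxyphenyl)-2-methoxyethan-1-one, via dichloroboron chelate 5 (not isolated)
Conditions: BCl3 (1.2 equiv), CH2Cl2, −78 °C to 0 °C; then H2O
Reagents that add atoms: none
Why: Lewis acid ether cleavage with BCl3 should be selective for the methoxy group ortho to the ketone, because only this oxygen can form a six-membered boron chelate with the carbonyl group before chloride attacks its methyl group, while the other aryl ethers and the aliphatic ether react only at higher temperature.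

**Step 3**
Reactants: 6 1-(2-hydroxy-3,4,5-trimethoxyphenyl)-2-methoxyethan-1-one; 7 4-(allyloxy)benzoyl chloride
Product: 8 1-[4-(allyloxy)phenyl]-3-(2-hydroxy-3,4,5-trimethoxyphenyl)-2-methoxypropane-1,3-dione (racemic at the labile methine)
Conditions: LiN(SiMe3)2 (3.3 equiv), THF, −78 °C; then 7 (1.0 equiv), −78 °C to rt; 1 M HCl
Reagents that add atoms: none
Why: Claisen-type C-aroylation of the dilithium phenolate-enolate of 6, the direct variant of the Baker–Venkataraman route to 2'-hydroxy-1,3-diketones, is driven by deprotonation of the product by the third equivalent of base, and any ester formed at the phenolate oxygen would rearrange to the same diketone under these conditions.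

**Step 4**
Reactants: 8 1-[4-(allyloxy)phenyl]-3-(2-hydroxy-3,4,5-trimethoxyphenyl)-2-methoxypropane-1,3-dione
Product: 11 4'-allyloxy-5-hydroxy-3,6,7,8-tetramethoxyflavone, via quinone monoketal 9 (not isolated), via cyclised ketal 10 (not isolated)
Conditions: PhI(OAc)2 (1.05 equiv), MeOH–CH2Cl2 (1:9), 0 °C; then i-Pr2NEt (3 equiv), 0 °C to rt; then CF3CO2H (6 equiv), rt
Reagents that add atoms: methanol, CO (one of the two ketal methoxy groups of 9 comes from it, and either one can be the group retained at C8)
Why: Proposed new method: PhI(OAc)2 would bind the phenol oxygen of 8 and methanol would attack the para carbon C5', where the methoxy group stabilises the positive charge, to give the 2-acyl quinone monoketal 9; under base the enolate oxygen of the 1,3-diketone would then add to C6', which is β to both the ring carbonyl and the side-chain carbonyl, and acid would ionise the ketal of adduct 10 to an arenium ion that loses the C8a proton, so that the benzene ring returns with the free hydroxyl at C5 and a methoxy group at C8. The closest known reaction types are the oxidation of 4-methoxyphenols to quinone monoketals by PhI(OAc)2 in methanol and the conjugate addition of nucleophiles to 2-acyl quinone monoketals with re-aromatisation by loss of methanol; new is the diketone enol oxygen as internal nucleophile, which forms the O1–C8a bond of a chromone at a carbon that carried only hydrogen. Ring C closes in the 6-endo-trig mode (oxa-Michael addition), which is allowed; the alternatives would be a four-membered ring through C3 or a spiro furanone at the acyl-bearing carbon C1', which is disfavoured because the acyl group withdraws charge from that carbon. No stereocentre survives, because the sp3 carbon C8a of 10 becomes an arene carbon and C3 an alkene carbon. The step needs the phenol to be oxidised before the diketone and the internal oxygen to beat methanol at C6': the electron-rich para-methoxyphenol should be the fastest site for the iodine reagent while the α-methoxy diketone sits mainly in its unreactive diketo form, methanol is kept dilute in CH2Cl2, and the base is added only after the oxidant is spent, which also protects product 11, itself a para-methoxyphenol. An ortho-ketal formed by attack at C3' would be funnelled to the same product, since C6' stays the β-carbon and loss of methanol from C3' gives the same arene.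

**Step 5**
Reactants: 11 4'-allyloxy-5-hydroxy-3,6,7,8-tetramethoxyflavone
Product: 12 calycopterin (5,4'-dihydroxy-3,6,7,8-tetramethoxyflavone)
Conditions: Pd(PPh3)4 (5 mol %), morpholine (5 equiv), THF, rt
Reagents that add atoms: none
Why: Zerovalent palladium ionises the allyl aryl ether to a π-allyl complex and the phenolate, and morpholine traps the allyl fragment (Tsuji–Trost deallylation), which should leave the methyl ethers, the chelated 5-hydroxyl and the chromone untouched.

**Compound list**
1 | 1,2,3,4-tetramethoxybenzene | COc1ccc(OC)c(OC)c1OC | starting material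
2 | N,2-dimethoxy-N-methylacetamide | COCC(=O)N(C)OC | starting material
3 | (2,3,4,5-tetramethoxyphenyl)lithium | [Li]c1cc(OC)c(OC)c(OC)c1OC | intermediate
4 | 2-methoxy-1-(2,3,4,5-tetramethoxyphenyl)ethan-1-one | COCC(=O)c1cc(OC)c(OC)c(OC)c1OC | intermediate
5 | dichloro[6-(methoxyacetyl)-2,3,4-trimethoxyphenoxy]borane | COCC(=O)c1cc(OC)c(OC)c(OC)c1OB(Cl)Cl | intermediate
6 | 1-(2-hydroxy-3,4,5-trimethoxyphenyl)-2-methoxyethan-1-one | COCC(=O)c1cc(OC)c(OC)c(OC)c1O | intermediate
7 | 4-(allyloxy)benzoyl chloride | C=CCOc1ccc(C(=O)Cl)cc1 | starting material
8 | 1-[4-(allyloxy)phenyl]-3-(2-hydroxy-3,4,5-trimethoxyphenyl)-2-methoxypropane-1,3-dione (diketo tautomer drawn; methine labile, racemic) | COC(C(=O)c1ccc(OCC=C)cc1)C(=O)c1cc(OC)c(OC)c(OC)c1O | intermediate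
9 | 2-{3-[4-(allyloxy)phenyl]-2-methoxy-3-oxopropanoyl}-4,4,5,6-tetramethoxycyclohexa-2,5-dien-1-one (methine labile, racemic) | COC(C(=O)c1ccc(OCC=C)cc1)C(=O)C1=CC(OC)(OC)C(OC)=C(OC)C1=O | intermediate
10 | 2-[4-(allyloxy)phenyl]-5-hydroxy-3,6,7,8,8-pentamethoxy-8,8a-dihydro-4H-chromen-4-one (enol tautomer drawn; racemic at C8a) | COC1=C(c2ccc(OCC=C)cc2)OC2C(=C(O)C(OC)=C(OC)C2(OC)OC)C1=O | intermediate
11 | 4'-allyloxy-5-hydroxy-3,6,7,8-tetramethoxyflavone | COc1c(OC)c(O)c2c(=O)c(OC)c(-c3ccc(OCC=C)cc3)oc2c1OC | intermediate
12 | calycopterin, 5-hydroxy-2-(4-hydroxyphenyl)-3,6,7,8-tetramethoxy-4H-chromen-4-one | COc1c(OC)c(O)c2c(=O)c(OC)c(-c3ccc(O)cc3)oc2c1OC | target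

Total step count: 5. Longest linear sequence: 5 steps.

**Steps most likely to fail**

Step 4 (proposed new method). The oxidant may attack the diketone instead of the phenol, solvent methanol may add to C6' in place of the enol oxygen, an ortho-ketal may dimerise before it cyclises, or leftover oxidant may dearomatise the product. The fallback uses known halogenation and coupling chemistry and sets out from 6. Electrophilic bromination with N-bromosuccinimide (MeCN, 0 °C) at the only free ring position would give 1-(2-bromo-6-hydroxy-3,4,5-trimethoxyphenyl)-2-methoxyethan-1-one F1. Aroylation with 7 under the conditions of step 3 would give the bromo diketone 1-[4-(allyloxy)phenyl]-3-(2-bromo-6-hydroxy-3,4,5-trimethoxyphenyl)-2-methoxypropane-1,3-dione F2. An Ullmann-type intramolecular O-arylation of the diketone enolate oxygen (CuI 10 mol %, 1,10-phenanthroline, K2CO3, DMF, 100 °C), the known route from 1-(2-bromoaryl)-1,3-diketones to flavones, would then return to the route at 11.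

Step 3. Acylation may stop at the phenolate oxygen, a second aroyl group may be taken up, or the diketone may undergo retro-Claisen cleavage at work-up. The fallback separates the two events and sets out from 6. O-aroylation with 7 (pyridine, CH2Cl2, 0 °C) would give the isolated ester 6-(methoxyacetyl)-2,3,4-trimethoxyphenyl 4-(allyloxy)benzoate F3. A Baker–Venkataraman rearrangement (KOt-Bu, THF, 0 °C) would then transfer the aroyl group intramolecularly to the enolate carbon and return to the route at 8.

Step 2. Ether cleavage may go on to the neighbouring C3' methoxy group or reach the aliphatic methyl ether. The fallback replaces Lewis acid cleavage by an oxidation-reduction sequence and sets out from 4. Oxidative demethylation of the para pair of methoxy groups with (NH4)2Ce(NO3)6 (MeCN–H2O, 0 °C) would give the acylquinone 2,3-dimethoxy-5-(methoxyacetyl)cyclohexa-2,5-diene-1,4-dione F4. Reduction with Na2S2O4 would give the hydroquinone 1-(2,5-dihydroxy-3,4-dimethoxyphenyl)-2-methoxyethan-1-one F5. Methylation of its non-chelated hydroxyl (MeI 1 equiv, K2CO3, acetone) would return to the route at 6.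

**Further compounds**
F1 | step 4 | 1-(2-bromo-6-hydroxy-3,4,5-trimethoxyphenyl)-2-methoxyethan-1-one | COCC(=O)c1c(Br)c(OC)c(OC)c(OC)c1O
F2 | step 4 | 1-[4-(allyloxy)phenyl]-3-(2-bromo-6-hydroxy-3,4,5-trimethoxyphenyl)-2-methoxypropane-1,3-dione (methine labile, racemic) | COC(C(=O)c1ccc(OCC=C)cc1)C(=O)c1c(Br)c(OC)c(OC)c(OC)c1O
F3 | step 3 | 6-(methoxyacetyl)-2,3,4-trimethoxyphenyl 4-(allyloxy)benzoate | COCC(=O)c1cc(OC)c(OC)c(OC)c1OC(=O)c1ccc(OCC=C)cc1
F4 | step 2 | 2,3-dimethoxy-5-(methoxyacetyl)cyclohexa-2,5-diene-1,4-dione | COCC(=O)C1=CC(=O)C(OC)=C(OC)C1=O
F5 | step 2 | 1-(2,5-dihydroxy-3,4-dimethoxyphenyl)-2-methoxyethan-1-one | COCC(=O)c1cc(O)c(OC)c(OC)c1O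
A1 | direct plan | 4-hydroxy-5-methoxy-6-(methoxymethyl)-2H-pyran-2-one | COCC1=C(OC)C(O)=CC(=O)O1
A2 | direct plan | 2-(4-benzyloxyphenyl)-3,8-dimethoxy-7-(methoxymethyl)-4H,5H-pyrano[4,3-b]pyran-4,5-dione | COCC1=C(OC)C2=C(C(=O)O1)C(=O)C(OC)=C(O2)c1ccc(OCc3ccccc3)cc1
A3 | direct plan | 4'-benzyloxy-5,7-dihydroxy-3,6,8-trimethoxyflavone | COc1c(O)c(OC)c2oc(-c3ccc(OCc4ccccc4)cc3)c(OC)c(=O)c2c1O
A4 | direct plan | 4'-benzyloxy-5-hydroxy-3,6,7,8-tetramethoxyflavone | COc1c(OC)c(O)c2c(=O)c(OC)c(-c3ccc(OCc4ccccc4)cc3)oc2c1OC
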